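**Plan**

- Retrosynthetic cuts, in order: the C3–O acyl bond (ester), the C3–C3a bond (ring B), the O1–C2 allylic ether bond, and the C3a–I bond.
- Forward: ring A is bought as 2,4-dihydroxyacetophenone and iodinated at the future C3a. O1–C2 is made by palladium-catalysed allylic etherification with a racemic vinyl epoxide. Ring B is then closed from C3a to C3. The acyl chain, made separately from crotonaldehyde, is joined last.
- Feature used: C3 is a carbinol carbon bonded directly to C3a of ring A, and C3a is ortho to O1, which carries C2. An aryl–metal at C3a and an aldehyde at C3 are therefore 1,5-related through O1–C2 and close ring B by carbonyl addition. Aryl–chromium is chosen because it adds to the aldehyde but not to the C5 acetyl ketone or across the C2 isopropenyl double bond, which an aryl radical or an aryl–nickel or aryl–palladium species would attack (5-exo).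
- Stereochemistry: C2 (R) comes from the ligand-controlled etherification of the racemic epoxide. C3 (S, trans to isopropenyl) comes from substrate control in the ring closure. The Z-alkene comes from (Z)-2-iodobut-2-enal and is carried through a retentive lithiation–carboxylation.

Key step: step 5

Assumption: the (S,S)-ligand is taken to give the R configuration at C2 in step 3; if the first run shows the opposite sense, the (R,R)-ligand is used with nothing else changed.

**Route**

Step 1
Reactants: 1 1-(2,4-dihydroxyphenyl)ethanone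
Product: 2 1-(2,4-dihydroxy-5-iodophenyl)ethanone
Conditions: NIS (1.05 equiv), TsOH·H2O (10 mol%), MeCN, 0 °C to rt; recrystallisation
Reagents that add atoms: N-iodosuccinimide, O=C1CCC(=O)N1I
Why: Electrophilic aromatic iodination; C5 is para to the hydrogen-bonded C2 hydroxyl, ortho to the C4 hydroxyl and less crowded than C3 between the two hydroxyls, so iodine should enter at the carbon that becomes C3a.

Step 2
Reactants: 3 2-methylprop-2-enal (methacrolein)
Product: 4 rac-2-(prop-1-en-2-yl)oxirane
Conditions: Me3S+ I−, KOtBu, DMSO–THF, 0 °C to rt; distillation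
Reagents that add atoms: trimethylsulfonium iodide, C[S+](C)C.[I-]
Why: Corey–Chaykovsky epoxidation: the unstabilised sulfonium ylide adds 1,2 to the enal carbonyl and closes to the vinyl epoxide; the racemate is acceptable because step 3 converts both enantiomers.

Step 3
Reactants: 2 1-(2,4-dihydroxy-5-iodophenyl)ethanone; 4 rac-2-(prop-1-en-2-yl)oxirane (1.5 equiv)
Product: 5 1-[2-hydroxy-4-{[(2R)-1-hydroxy-3-methylbut-3-en-2-yl]oxy}-5-iodophenyl]ethanone
Conditions: Pd2(dba)3·CHCl3 (1 mol%), (1S,2S)-N,N′-bis[2-(diphenylphosphanyl)benzoyl]cyclohexane-1,2-diamine (3 mol%), CH2Cl2, rt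
Reagents that add atoms: none
Why: Tsuji–Trost allylic etherification run as a dynamic kinetic asymmetric transformation: zerovalent palladium opens either epoxide enantiomer to π-allyl complexes that interconvert through the unsubstituted CH2 terminus, the acidic non-chelated C4 phenol protonates the alkoxide and is delivered to the adjacent allyl terminus (branched ether), and the chiral ligand sets C2 as R; the aryl iodide should not react at room temperature.

Step 4
Reactants: 5 1-[2-hydroxy-4-{[(2R)-1-hydroxy-3-methylbut-3-en-2-yl]oxy}-5-iodophenyl]ethanone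
Product: 6 (2R)-2-(4-acetyl-5-hydroxy-2-iodophenoxy)-3-methylbut-3-enal
Conditions: Dess–Martin periodinane (1.3 equiv), pyridine (3 equiv), CH2Cl2, 0 °C; filtered, concentrated cold, used at once
Reagents that add atoms: none
Why: Dess–Martin oxidation under buffered, non-basic conditions should give the aldehyde without enolising C2, which is allylic and α to oxygen; the aldehyde is not stored or chromatographed.

Step 5
Reactants: 6 (2R)-2-(4-acetyl-5-hydroxy-2-iodophenoxy)-3-methylbut-3-enal
Product: 7 1-[(2R,3S)-3,6-dihydroxy-2-(prop-1-en-2-yl)-2,3-dihydro-1-benzofuran-5-yl]ethanone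
Conditions: CrCl2 (4 equiv), NiCl2 (1 mol%), degassed DMSO, rt; aq. NH4Cl work-up
Reagents that add atoms: none
Why: Nozaki–Hiyama–Kishi ring closure: zerovalent nickel, formed from NiCl2 and CrCl2, inserts into the C3a–I bond, the aryl group passes to trivalent chromium, and the aryl–chromium σ-bond adds to the C3 aldehyde; the closest known type is the nickel/chromium-mediated intramolecular coupling of aryl iodides with aldehydes. Ring B closes in a 5-exo-trig mode with the C3a–Cr bond lying in the plane of ring A, so the arene π system need not bend towards C3. The new stereocentre C3 is controlled by C2: the chromium-bound carbonyl oxygen turns away from the isopropenyl group, so the C3–O bond should form trans to it and C3 becomes S. The step needs aldehyde-over-ketone selectivity, which the aldehyde-selective organochromium secures (the C5 acetyl is also out of reach). It also needs carbonyl addition in preference to 5-exo carbometalation of the isopropenyl double bond, which aryl–chromium does not undergo and which is held down at the nickel stage by keeping NiCl2 at 1 mol% under a large excess of CrCl2. The neutral medium should leave C2 of the aldehyde intact during its short life.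

Step 6
Reactants: 7 1-[(2R,3S)-3,6-dihydroxy-2-(prop-1-en-2-yl)-2,3-dihydro-1-benzofuran-5-yl]ethanone
Product: 8 1-[(2R,3S)-6-{[tert-butyl(dimethyl)silyl]oxy}-3-hydroxy-2-(prop-1-en-2-yl)-2,3-dihydro-1-benzofuran-5-yl]ethanone
Conditions: TBSCl (1.2 equiv), Et3N (2 equiv), CH2Cl2, 0 °C to rt
Reagents that add atoms: tert-butyldimethylsilyl chloride, CC(C)(C)[Si](C)(C)Cl
Why: Phenol-selective silylation: triethylamine deprotonates the phenol, while the hindered secondary benzylic alcohol should not be silylated without a nucleophilic catalyst; the silyl ether blocks phenol acylation and para-quinone-methide formation in step 11.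

Step 7
Reactants: 9 (E)-but-2-enal (crotonaldehyde)
Product: 10 (Z)-2-iodobut-2-enal
Conditions: I2 (1.5 equiv), K2CO3 (1.2 equiv), DMAP (0.2 equiv), THF–H2O (1:1), rt
Reagents that add atoms: iodine, II
Why: α-Iodination of the enal by conjugate addition of DMAP, iodination of the enolate and elimination (Baylis–Hillman-type addition–elimination), which should give the isomer with iodine cis to the methyl group.

Step 8
Reactants: 10 (Z)-2-iodobut-2-enal
Product: 11 (Z)-2-iodobut-2-en-1-ol
Conditions: NaBH4, CeCl3·7H2O, MeOH, 0 °C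
Reagents that add atoms: none
Why: Luche reduction: 1,2-selective reduction of the enal that leaves the vinyl iodide and the alkene geometry untouched.

Step 9
Reactants: 11 (Z)-2-iodobut-2-en-1-ol
Product: 13 (Z)-2-(hydroxymethyl)but-2-enoic acid, via dilithio alkoxide 12 (not isolated)
Conditions: t-BuLi (3.1 equiv), Et2O, −78 °C; CO2 (g), −78 °C to rt; 1 M HCl
Reagents that add atoms: carbon dioxide, O=C=O
Why: Deprotonation and iodine–lithium exchange give an alkenyllithium that is configurationally stable at −78 °C, and carboxylation proceeds with retention, so the methyl group ends cis to the carboxyl group (Z).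

Step 10
Reactants: 13 (Z)-2-(hydroxymethyl)but-2-enoic acid
Product: 14 (Z)-2-(acetoxymethyl)but-2-enoic acid
Conditions: Ac2O (2.5 equiv), pyridine, 0 °C to rt; then H2O
Reagents that add atoms: acetic anhydride, CC(=O)OC(C)=O
Why: O-Acetylation of the primary allylic alcohol; any mixed anhydride formed at the carboxyl group is hydrolysed in the aqueous work-up.

Step 11
Reactants: 8 1-[(2R,3S)-6-{[tert-butyl(dimethyl)silyl]oxy}-3-hydroxy-2-(prop-1-en-2-yl)-2,3-dihydro-1-benzofuran-5-yl]ethanone; 14 (Z)-2-(acetoxymethyl)but-2-enoic acid (1.5 equiv)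
Product: 16 (2R,3S)-5-acetyl-6-{[tert-butyl(dimethyl)silyl]oxy}-2-(prop-1-en-2-yl)-2,3-dihydro-1-benzofuran-3-yl (Z)-2-(acetoxymethyl)but-2-enoate, via acid chloride 15 (not isolated)
Conditions: 14, (COCl)2, DMF (cat.), CH2Cl2, 0 °C to rt, evaporated; then 8, pyridine (3 equiv), CH2Cl2, 0 °C to rt
Reagents that add atoms: none
Why: Acylation of the C3 hydroxyl by the acid chloride without DMAP, so that Z/E isomerisation or allylic shift of the acetate by addition–elimination should be avoided; the C3–O bond is not broken, so the 3S configuration is kept.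

Step 12
Reactants: 16 (2R,3S)-5-acetyl-6-{[tert-butyl(dimethyl)silyl]oxy}-2-(prop-1-en-2-yl)-2,3-dihydro-1-benzofuran-3-yl (Z)-2-(acetoxymethyl)but-2-enoate
Product: 17 (2R,3S)-5-acetyl-6-hydroxy-2-(prop-1-en-2-yl)-2,3-dihydro-1-benzofuran-3-yl (Z)-2-(acetoxymethyl)but-2-enoate
Conditions: HF·pyridine, pyridine, THF, 0 °C
Reagents that add atoms: none
Why: Fluoride cleavage of the aryl silyl ether under buffered, non-basic conditions, which should spare the two esters, the isopropenyl group and the ionisable benzylic C3–O bond (no phenoxide is formed, so no para-quinone-methide elimination).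

**Compound list**

1 | 1-(2,4-dihydroxyphenyl)ethanone | CC(=O)c1ccc(O)cc1O | starting material
2 | 1-(2,4-dihydroxy-5-iodophenyl)ethanone | CC(=O)c1cc(I)c(O)cc1O | intermediate
3 | 2-methylprop-2-enal | C=C(C)C=O | starting material
4 | rac-2-(prop-1-en-2-yl)oxirane | C=C(C)C1CO1 | intermediate
5 | 1-[2-hydroxy-4-{[(2R)-1-hydroxy-3-methylbut-3-en-2-yl]oxy}-5-iodophenyl]ethanone | C=C(C)[C@H](CO)Oc1cc(O)c(C(C)=O)cc1I | intermediate
6 | (2R)-2-(4-acetyl-5-hydroxy-2-iodophenoxy)-3-methylbut-3-enal | C=C(C)[C@H](C=O)Oc1cc(O)c(C(C)=O)cc1I | intermediate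
7 | 1-[(2R,3S)-3,6-dihydroxy-2-(prop-1-en-2-yl)-2,3-dihydro-1-benzofuran-5-yl]ethanone | C=C(C)[C@H]1Oc2cc(O)c(C(C)=O)cc2[C@@H]1O | intermediate
8 | 1-[(2R,3S)-6-{[tert-butyl(dimethyl)silyl]oxy}-3-hydroxy-2-(prop-1-en-2-yl)-2,3-dihydro-1-benzofuran-5-yl]ethanone | C=C(C)[C@H]1Oc2cc(O[Si](C)(C)C(C)(C)C)c(C(C)=O)cc2[C@@H]1O | intermediate
9 | (E)-but-2-enal | C/C=C/C=O | starting material
10 | (Z)-2-iodobut-2-enal | C/C=C(\I)C=O | intermediate
11 | (Z)-2-iodobut-2-en-1-ol | C/C=C(\I)CO | intermediate
12 | lithium 2-lithiobut-2-en-1-olate (lithium on C2 cis to the methyl group) | C/C=C(\[Li])CO[Li] | intermediate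
13 | (Z)-2-(hydroxymethyl)but-2-enoic acid | C/C=C(\C(=O)O)CO | intermediate
14 | (Z)-2-(acetoxymethyl)but-2-enoic acid | C/C=C(\C(=O)O)COC(C)=O | intermediate
15 | (Z)-2-(acetoxymethyl)but-2-enoyl chloride | C/C=C(\C(Cl)=O)COC(C)=O | intermediate
16 | (2R,3S)-5-acetyl-6-{[tert-butyl(dimethyl)silyl]oxy}-2-(prop-1-en-2-yl)-2,3-dihydro-1-benzofuran-3-yl (Z)-2-(acetoxymethyl)but-2-enoate | C=C(C)[C@H]1Oc2cc(O[Si](C)(C)C(C)(C)C)c(C(C)=O)cc2[C@@H]1OC(=O)/C(=C\C)COC(C)=O | intermediate
17 | (2R,3S)-5-acetyl-6-hydroxy-2-(prop-1-en-2-yl)-2,3-dihydro-1-benzofuran-3-yl (Z)-2-(acetoxymethyl)but-2-enoate | C=C(C)[C@H]1Oc2cc(O)c(C(C)=O)cc2[C@@H]1OC(=O)/C(=C\C)COC(C)=O | target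

**Step count and risks**

Total step count: 12. Longest linear sequence: 7 steps (1 → 2 → 5 → 6 → 7 → 8 → 16 → 17).

Steps most likely to fail:

1. Step 5. The aryl–nickel intermediate may add across the isopropenyl double bond before it hands the aryl group to chromium. The aryl–chromium may also be protonated by the free phenol, or the aldehyde may lose its C2 configuration or shift its double bond into conjugation while it waits. The fallback sets out from 5 and avoids aryl–nickel and aryl–palladium species altogether. Copper-catalysed borylation of the C–I bond (CuI, PBu3, KOtBu, bis(pinacolato)diboron, THF, rt) should give 1-[2-hydroxy-4-{[(2R)-1-hydroxy-3-methylbut-3-en-2-yl]oxy}-5-(4,4,5,5-tetramethyl-1,3,2-dioxaborolan-2-yl)phenyl]ethanone F1. Dess–Martin oxidation as in step 4 should then give (2R)-2-[4-acetyl-5-hydroxy-2-(4,4,5,5-tetramethyl-1,3,2-dioxaborolan-2-yl)phenoxy]-3-methylbut-3-enal F2. Rhodium-catalysed intramolecular 1,2-addition of the aryl boronate to the aldehyde ([Rh(OH)(cod)]2, dioxane–H2O, rt) closes ring B and returns to the route at 7.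

2. Step 3. The phenol may attack the unsubstituted allyl terminus and give the linear ether, or the hindered ortho-iodophenol may add with poor facial selectivity. The fallback sets out from 4 and 2 and sets C2 by resolution and inversion. Hydrolytic kinetic resolution of 4 (chiral (salen)Co(OAc), salen = N,N′-bis(3,5-di-tert-butylsalicylidene)cyclohexane-1,2-diamine, 0.45 equiv H2O) should give (2S)-3-methylbut-3-ene-1,2-diol F3, the unreacted epoxide being distilled off. Silylation of the primary hydroxyl (TBSCl, imidazole, CH2Cl2, −20 °C) gives (2S)-1-{[tert-butyl(dimethyl)silyl]oxy}-3-methylbut-3-en-2-ol F4. A Mitsunobu reaction with 2 (PPh3, diisopropyl azodicarboxylate, THF, 0 °C), in which only the acidic non-chelated C4 phenol reacts and the carbinol centre is inverted, gives 1-[4-{[(2R)-1-{[tert-butyl(dimethyl)silyl]oxy}-3-methylbut-3-en-2-yl]oxy}-2-hydroxy-5-iodophenyl]ethanone F5. Desilylation with HF·pyridine returns to the route at 5.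

3. Step 11. Acyl activation may cause isomerisation of the Z double bond, allylic transposition of the acetate, or deconjugation through a vinylketene, and the hindered benzylic alcohol may acylate slowly. The fallback sets out from 11 and 8 and forms the acyl C–C bond by carbonylation, so no activated acid is involved. Silylation of 11 (TBSCl, imidazole) gives (Z)-tert-butyl[(2-iodobut-2-en-1-yl)oxy]dimethylsilane F6. Palladium-catalysed alkoxycarbonylation of F6 with 8 as the alcohol (PdCl2(PPh3)2, CO at 1 atm, Et3N, toluene, 60 °C) keeps the alkene geometry of the vinyl iodide and should give (2R,3S)-5-acetyl-6-{[tert-butyl(dimethyl)silyl]oxy}-2-(prop-1-en-2-yl)-2,3-dihydro-1-benzofuran-3-yl (Z)-2-({[tert-butyl(dimethyl)silyl]oxy}methyl)but-2-enoate F7. HF·pyridine removes both silyl groups to give (2R,3S)-5-acetyl-6-hydroxy-2-(prop-1-en-2-yl)-2,3-dihydro-1-benzofuran-3-yl (Z)-2-(hydroxymethyl)but-2-enoate F8. Acetylation of the primary allylic hydroxyl in preference to the hydrogen-bonded phenol (Ac2O 1.05 equiv, 2,4,6-collidine, CH2Cl2, −20 °C) comes back to the route at 17.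

**Further compounds**

F1 | step 5 | 1-[2-hydroxy-4-{[(2R)-1-hydroxy-3-methylbut-3-en-2-yl]oxy}-5-(4,4,5,5-tetramethyl-1,3,2-dioxaborolan-2-yl)phenyl]ethanone | C=C(C)[C@H](CO)Oc1cc(O)c(C(C)=O)cc1B1OC(C)(C)C(C)(C)O1
F2 | step 5 | (2R)-2-[4-acetyl-5-hydroxy-2-(4,4,5,5-tetramethyl-1,3,2-dioxaborolan-2-yl)phenoxy]-3-methylbut-3-enal | C=C(C)[C@H](C=O)Oc1cc(O)c(C(C)=O)cc1B1OC(C)(C)C(C)(C)O1
F3 | step 3 | (2S)-3-methylbut-3-ene-1,2-diol | C=C(C)[C@@H](CO)O
F4 | step 3 | (2S)-1-{[tert-butyl(dimethyl)silyl]oxy}-3-methylbut-3-en-2-ol | C=C(C)[C@@H](CO[Si](C)(C)C(C)(C)C)O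
F5 | step 3 | 1-[4-{[(2R)-1-{[tert-butyl(dimethyl)silyl]oxy}-3-methylbut-3-en-2-yl]oxy}-2-hydroxy-5-iodophenyl]ethanone | C=C(C)[C@H](CO[Si](C)(C)C(C)(C)C)Oc1cc(O)c(C(C)=O)cc1I
F6 | step 11 | (Z)-tert-butyl[(2-iodobut-2-en-1-yl)oxy]dimethylsilane | C/C=C(\I)CO[Si](C)(C)C(C)(C)C
F7 | step 11 | (2R,3S)-5-acetyl-6-{[tert-butyl(dimethyl)silyl]oxy}-2-(prop-1-en-2-yl)-2,3-dihydro-1-benzofuran-3-yl (Z)-2-({[tert-butyl(dimethyl)silyl]oxy}methyl)but-2-enoate | C=C(C)[C@H]1Oc2cc(O[Si](C)(C)C(C)(C)C)c(C(C)=O)cc2[C@@H]1OC(=O)/C(=C\C)CO[Si](C)(C)C(C)(C)C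
F8 | step 11 | (2R,3S)-5-acetyl-6-hydroxy-2-(prop-1-en-2-yl)-2,3-dihydro-1-benzofuran-3-yl (Z)-2-(hydroxymethyl)but-2-enoate | C=C(C)[C@H]1Oc2cc(O)c(C(C)=O)cc2[C@@H]1OC(=O)/C(=C\C)CO
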